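**Retrosynthetic overview**
1. Rings A and B are bought intact as acetophenone 1 (ring A: three methoxy groups plus the phenol that becomes O1) and aldehyde 2 (ring B).
2. C2–C3 disconnection (flavone numbering): chalcone 3 from 1 + 2 by aldol condensation.
3. O1–C2 disconnection: ring C is closed by oxidative C–O cyclisation of 3, through flavanone 4, to the C8-unsubstituted flavone 5.
4. Key disconnection C8–O: the only free hydroxyl is installed last by direct C8–H oxygenation of 5 (aryl ester 6, cleaved in the same pot) to give target 7, so no protecting group and no selective methylation or demethylation is needed.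
5. Ring order: A and B preformed, ring C in step 2, C8–O bond in step 3.

Assumption: the target has no stereocentre or stereoaxis, so "single enantiomer" is met automatically (the E-alkene of 3 and the racemic centre of 4 are erased in step 2); 1 is taken as a catalogue compound, and 4,5-dichlorophthaloyl peroxide is a pre-formed reagent (from 4,5-dichlorophthaloyl chloride and Na2CO3·1.5H2O2), not counted as a route step.

**Step 1**
Reactants: 1 2'-hydroxy-4',5',6'-trimethoxyacetophenone; 2 3,4,5-trimethoxybenzaldehyde
Product: 3 (E)-2'-hydroxy-3,4,5,4',5',6'-hexamethoxychalcone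
Conditions: KOH (3 equiv, 50% aq), EtOH, rt, 24–48 h; then 1 M HCl
Reagents that add atoms: none
Why: Claisen–Schmidt (crossed aldol) condensation, in which the enolate of 1 adds to the non-enolisable aldehyde 2 and E1cB dehydration gives the conjugated E-enone under thermodynamic control; any flavanone formed alongside is harmless because it is also converted in step 2.

**Step 2**
Reactants: 3 (E)-2'-hydroxy-3,4,5,4',5',6'-hexamethoxychalcone
Product: 5 hexamethoxyflavone [5,6,7-trimethoxy-2-(3,4,5-trimethoxyphenyl)-4H-chromen-4-one], via racemic flavanone 4 (not isolated)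
Conditions: I2 (10 mol%), DMSO, 120 °C, 3 h; aq Na2S2O3 work-up
Reagents that add atoms: none
Why: Iodine-catalysed oxidative cyclisation in DMSO, in which 6-endo oxa-Michael addition of the phenol forms the O1–C2 bond (flavanone 4), iodination at C3 and loss of HI dehydrogenate C2–C3, and DMSO reoxidises HI to I2; the C2 centre of 4 is destroyed, so no stereocontrol is needed.

**Step 3**
Reactants: 5 hexamethoxyflavone [5,6,7-trimethoxy-2-(3,4,5-trimethoxyphenyl)-4H-chromen-4-one]
Product: 7 target 8-hydroxy-5,6,7,3',4',5'-hexamethoxyflavone, via flavon-8-yl hydrogen 4,5-dichlorophthalate 6 (not isolated)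
Conditions: 4,5-dichlorophthaloyl peroxide (1.2 equiv), (CF3)2CHOH, 0 °C to rt, dark, 12 h; evaporate; then Na2S2O3 (0.2 equiv, peroxide scavenger), NaHCO3, THF/H2O, 40 °C, Ar; 1 M HCl work-up
Reagents that add atoms: 4,5-dichlorophthaloyl peroxide, O=C1OOC(=O)c2cc(Cl)c(Cl)cc12
Why: Proposed new method: a cyclic diacyl peroxide transfers one oxygen to an arene C–H when the π-system attacks the O–O bond (C–O bond formation to a cyclohexadienyl/carboxyl radical pair, then H-abstraction by the tethered carboxyl), and in 5 the only C–H of ring A, C8, is the most nucleophilic carbon (para to 5-OMe, ortho to 7-OMe and O1, the site where 5,7-dioxygenated flavones are brominated), whereas ring B C2'/C6' has only two activating oxygens and is deactivated by conjugation to the electron-poor C2 of the pyranone (more so when C4=O is hydrogen-bonded by the fluorinated alcohol) and C3–H is a push–pull vinyl position; the product is born as the electron-poor ester 6 on a fully substituted ring A, which blocks over-oxidation to the 5,8-quinone until the oxidant is destroyed, and the ortho-carboxylate then cleaves the ester under bicarbonate by neighbouring-group participation; closest known reaction type: metal-free arene C–H hydroxylation of anisoles and alkylbenzenes with phthaloyl peroxides, not yet shown on flavones/chromones or at C8 of a fully O-methylated flavone (the known C8 hydroxylation, Elbs persulfate oxidation, needs a free 5-OH).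

**Compound list**
1 | 2'-hydroxy-4',5',6'-trimethoxyacetophenone [1-(6-hydroxy-2,3,4-trimethoxyphenyl)ethan-1-one] | CC(=O)c1c(O)cc(OC)c(OC)c1OC | starting material
2 | 3,4,5-trimethoxybenzaldehyde | COc1cc(C=O)cc(OC)c1OC | starting material
3 | (E)-1-(6-hydroxy-2,3,4-trimethoxyphenyl)-3-(3,4,5-trimethoxyphenyl)prop-2-en-1-one (chalcone) | COc1cc(/C=C/C(=O)c2c(O)cc(OC)c(OC)c2OC)cc(OC)c1OC | intermediate
4 | racemic 5,6,7-trimethoxy-2-(3,4,5-trimethoxyphenyl)chroman-4-one (flavanone, both enantiomers) | COc1cc(C2CC(=O)c3c(OC)c(OC)c(OC)cc3O2)cc(OC)c1OC | intermediate (not isolated)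
5 | 5,6,7-trimethoxy-2-(3,4,5-trimethoxyphenyl)-4H-chromen-4-one (5,6,7,3',4',5'-hexamethoxyflavone) | COc1cc(-c2cc(=O)c3c(OC)c(OC)c(OC)cc3o2)cc(OC)c1OC | intermediate
6 | 4,5-dichloro-2-({[5,6,7-trimethoxy-4-oxo-2-(3,4,5-trimethoxyphenyl)-4H-chromen-8-yl]oxy}carbonyl)benzoic acid | COc1cc(-c2cc(=O)c3c(OC)c(OC)c(OC)c(OC(=O)c4cc(Cl)c(Cl)cc4C(=O)O)c3o2)cc(OC)c1OC | intermediate (not isolated)
7 | 8-hydroxy-5,6,7-trimethoxy-2-(3,4,5-trimethoxyphenyl)-4H-chromen-4-one (8-hydroxy-5,6,7,3',4',5'-hexamethoxyflavone, achiral) | COc1cc(-c2cc(=O)c3c(OC)c(OC)c(OC)c(O)c3o2)cc(OC)c1OC | target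

**Totals**
Total step count: 3. Longest linear sequence: 3 steps (1 → 3 → 5 → 7; aldehyde 2 enters in step 1).

**Steps most likely to fail, with fallbacks**

Step 3 (the new C–H oxygenation) is the main risk. It could fail by attack at ring B C2'/C6' or at C3, by single-electron oxidation with demethylation to quinones, or by air oxidation of 7 in base. The peroxide is also an energetic reagent and should be handled on small scale behind a shield. The fallback uses known chemistry and sets out from 5. NBS (1.05 equiv) in DMF at 0 °C to rt brominates the same activated position to give 8-bromo-5,6,7-trimethoxy-2-(3,4,5-trimethoxyphenyl)-4H-chromen-4-one F1. Palladium-catalysed C–O coupling of F1 with (E)-benzaldoxime as a hydroxide surrogate (Pd2(dba)3 as the zerovalent palladium source, tBuBrettPhos, Cs2CO3, DMF, 80 °C) gives the O-aryl oxime 8-{[(E)-benzylideneamino]oxy}-5,6,7-trimethoxy-2-(3,4,5-trimethoxyphenyl)-4H-chromen-4-one F2. F2 is not isolated and fragments under the same carbonate conditions to benzonitrile and the phenoxide, and acidification brings the route back at 7. This costs one extra step.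

Step 2 could fail through HI-mediated loss of the 5-O-methyl group (peri to the carbonyl) or through iodination of the activated ring A C–H. The fallback sets out from 3 and separates ring closure from dehydrogenation. NaOAc in refluxing EtOH closes ring C by oxa-Michael addition to give flavanone 4, which is now isolated. DDQ in refluxing 1,4-dioxane then dehydrogenates 4 by hydride abstraction, with no iodine or HI present, and the route is rejoined at 5. This fallback makes no compound outside the list (F0).

Step 1 could fail through sluggish condensation of the di-ortho-substituted, twisted acetyl group or through Cannizzaro loss of 2. The fallback is a Baker–Venkataraman sequence that sets out from 1. 3,4,5-Trimethoxybenzoyl chloride in pyridine at rt gives the aryl ester 2-acetyl-3,4,5-trimethoxyphenyl 3,4,5-trimethoxybenzoate F3. KOH in pyridine at 50 °C effects the O-to-C acyl shift to the diketone 1-(6-hydroxy-2,3,4-trimethoxyphenyl)-3-(3,4,5-trimethoxyphenyl)propane-1,3-dione F4. Cyclodehydration of F4 (catalytic H2SO4, AcOH, 100 °C) rejoins the route at 5, bypassing 3 and 4.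

**Further compounds**
F1 | step 3 | 8-bromo-5,6,7-trimethoxy-2-(3,4,5-trimethoxyphenyl)-4H-chromen-4-one | COc1cc(-c2cc(=O)c3c(OC)c(OC)c(OC)c(Br)c3o2)cc(OC)c1OC
F2 | step 3 | 8-{[(E)-benzylideneamino]oxy}-5,6,7-trimethoxy-2-(3,4,5-trimethoxyphenyl)-4H-chromen-4-one | COc1cc(-c2cc(=O)c3c(OC)c(OC)c(OC)c(O/N=C/c4ccccc4)c3o2)cc(OC)c1OC
F0 | step 2 | none | none
F3 | step 1 | 2-acetyl-3,4,5-trimethoxyphenyl 3,4,5-trimethoxybenzoate | CC(=O)c1c(OC(=O)c2cc(OC)c(OC)c(OC)c2)cc(OC)c(OC)c1OC
F4 | step 1 | 1-(6-hydroxy-2,3,4-trimethoxyphenyl)-3-(3,4,5-trimethoxyphenyl)propane-1,3-dione | COc1cc(C(=O)CC(=O)c2c(O)cc(OC)c(OC)c2OC)cc(OC)c1OC
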